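**Retrosynthetic overview**
1. The target is reached by hydrolysis of the two methyl esters of diaryl ether 16; ring B of 16 is revealed by dehydrogenation of the 3-aryloxycyclohexenone 15, so ring B stays non-aromatic until the penultimate step.
2. The C1'–O ether bond is cut to ring A phenol 12 and β-chloroenone 14, which comes from cyclic dione 6.
3. The feature used: in ring B the ether oxygen on C1' and the hydroxyl on C3' are 1,3 to each other, with C3' next to the C4' carboxyl. This is the oxygen pattern of a 2,4-dioxocyclohexane-1-carboxylate. Cutting C4'–C5' and C1'–C2' gives methyl acetoacetate (C2', C3', C4' and the carboxyl) and methyl 2-methoxydec-2-enoate (C1', C6' with its methoxy, C5' with its heptyl).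
4. Ring A phenol 12 comes from the same annulation with methyl dec-2-enoate, followed by aromatization and mono-O-methylation.
5. Ring order: the ring B carbocycle (step 2) and the ring A carbocycle (step 3) are closed independently; ring A is aromatized in step 4, ring B in step 8.

Key step: step 2

Remark: the target has no stereocentre. Enoate 3 is used as whatever Z/E mixture the olefination gives, and the ring B intermediates 6, 14 and 15 are carried as mixtures of diastereomers and tautomers, because all their sp3 centres disappear in step 8.

**Step 1**
Reactants: 1 octanal; 2 methyl 2-(dimethoxyphosphoryl)-2-methoxyacetate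
Product: 3 methyl (Z)-2-methoxydec-2-enoate
Conditions: NaH, THF, 0 °C → rt
Reagents that add atoms: none
Why: Horner–Wadsworth–Emmons olefination of an unhindered aliphatic aldehyde with the sodium salt of the α-methoxy phosphonoacetate should give the 2-methoxy enoate with the ester trans to the heptyl chain (Z) as the main isomer, and both geometric isomers converge in step 2.

**Step 2**
Reactants: 3 methyl (Z)-2-methoxydec-2-enoate; 4 methyl acetoacetate
Product: 6 methyl 6-heptyl-5-methoxy-2,4-dioxocyclohexane-1-carboxylate, via Michael adduct 5 (not isolated)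
Conditions: 4 (1.5 equiv), NaOMe (1.5 equiv), MeOH, reflux; then 1 M HCl, 0 °C, to pH 3
Reagents that add atoms: none
Why: Proposed new method: methoxide deprotonates 4 at its α-carbon, which adds to C3 of enoate 3 (bond C4'–C5'); after proton shuffling in adduct 5 the acetyl methyl carbanion attacks the ester carbonyl that came from 3 and expels methoxide (bond C1'–C2'), and the ring is trapped as its 1,3-dione enolate. The closest known reaction is the Michael–Dieckmann (Michael–Claisen) annulation of acetoacetates with simple alk-2-enoates, run as such in step 3; new here is the 2-methoxy-2-enoate acceptor, whose enol ether oxygen lowers the electrophilicity of the β-carbon and should make the conjugate addition slower and less favourable. Ring B is closed by a 6-(enolendo)-exo-trig acyl substitution, a favoured mode. The three sp3 centres formed (C4', C5', C6') are left uncontrolled on purpose, since step 8 removes all of them. The selectivity needed is regiochemical: the doubly activated α-CH2 of 4 is the only effective Michael donor and only the methyl carbanion can reach the ester through a six-membered transition state, so the substituents cannot end up in another order. The closure ends in an enolate far less basic than methoxide and should therefore drain the reversible addition, while methoxide in methanol leaves both methyl esters unchanged and cannot eliminate the methoxy group, which is never β to an enolate carbon in 5 or 6.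

**Step 3**
Reactants: 4 methyl acetoacetate; 7 methyl (E)-dec-2-enoate
Product: 9 methyl 6-heptyl-2,4-dioxocyclohexane-1-carboxylate, via Michael adduct 8 (not isolated)
Conditions: NaOMe, MeOH, reflux; then 1 M HCl, 0 °C
Reagents that add atoms: none
Why: The standard Michael–Dieckmann annulation of an acetoacetate with an unsubstituted alk-2-enoate should give the dihydroresorcylate, whose two sp3 centres are uncontrolled and are removed in step 4.

**Step 4**
Reactants: 9 methyl 6-heptyl-2,4-dioxocyclohexane-1-carboxylate
Product: 11 methyl 2-heptyl-4,6-dihydroxybenzoate, via bromodione 10 (not isolated)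
Conditions: Br2 (1.0 equiv), DMF, 0 °C → 80 °C
Reagents that add atoms: none
Why: Oxidative aromatization by bromination–dehydrobromination: the dione enol should consume the bromine at 0 °C, before any electron-rich arene is present, and warming should expel hydrogen bromide to leave the resorcylate.

**Step 5**
Reactants: 11 methyl 2-heptyl-4,6-dihydroxybenzoate
Product: 12 methyl 2-heptyl-6-hydroxy-4-methoxybenzoate
Conditions: MeI (1.1 equiv), K2CO3, acetone, rt
Reagents that add atoms: iodomethane, CI
Why: Williamson etherification should take place at the hydroxyl para to the ester, because the ortho hydroxyl is hydrogen-bonded to the ester carbonyl and is less acidic and less nucleophilic.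

**Step 6**
Reactants: 6 methyl 6-heptyl-5-methoxy-2,4-dioxocyclohexane-1-carboxylate
Product: 14 methyl 4-chloro-6-heptyl-5-methoxy-2-oxocyclohex-3-ene-1-carboxylate, via enol chlorooxalate 13 (not isolated)
Conditions: (COCl)2 (1.2 equiv), CH2Cl2, 0 °C → rt; crude 14 used directly
Reagents that add atoms: oxalyl chloride, O=C(Cl)C(Cl)=O
Why: β-Chloroenone formation from a cyclic 1,3-dione (O-acylation, conjugate addition of chloride, fragmentation to CO and CO2) should occur at the C1' oxygen, because the enol proton is expected to rest on the C3' oxygen, hydrogen-bonded to the ester carbonyl, which leaves the C1' oxygen as the nucleophilic carbonyl end of the vinylogous acid.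

**Step 7**
Reactants: 14 methyl 4-chloro-6-heptyl-5-methoxy-2-oxocyclohex-3-ene-1-carboxylate; 12 methyl 2-heptyl-6-hydroxy-4-methoxybenzoate
Product: 15 methyl 6-heptyl-4-[3-heptyl-5-methoxy-2-(methoxycarbonyl)phenoxy]-5-methoxy-2-oxocyclohex-3-ene-1-carboxylate
Conditions: 12 (1.3 equiv), K2CO3, MeCN, 50 °C, 14 added slowly
Reagents that add atoms: none
Why: Addition–elimination (vinylogous acyl substitution) of the phenoxide at the β-carbon of the chloroenone needs no metal catalyst, and since the phenol and the β-keto ester C–H are of similar acidity, phenoxide and neutral chloroenone should coexist, while slow addition keeps self-condensation of 14 down.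

**Step 8**
Reactants: 15 methyl 6-heptyl-4-[3-heptyl-5-methoxy-2-(methoxycarbonyl)phenoxy]-5-methoxy-2-oxocyclohex-3-ene-1-carboxylate
Product: 16 methyl 2-heptyl-4-[3-heptyl-5-methoxy-2-(methoxycarbonyl)phenoxy]-6-hydroxy-3-methoxybenzoate
Conditions: DDQ (1.2 equiv), 1,4-dioxane, 80 °C
Reagents that add atoms: none
Why: DDQ dehydrogenation of the dienol tautomer should proceed by hydride abstraction from C5'–H to a cation stabilized by the oxygens on C1' and C3', which loses the C6' proton to give the arene with the methoxy group kept, whereas ionization of the C6' methoxy would give a cation that neither ring oxygen stabilizes.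

**Step 9**
Reactants: 16 methyl 2-heptyl-4-[3-heptyl-5-methoxy-2-(methoxycarbonyl)phenoxy]-6-hydroxy-3-methoxybenzoate
Product: 17 4-(2-carboxy-3-heptyl-5-methoxyphenoxy)-2-heptyl-6-hydroxy-3-methoxybenzoic acid (CNP0151337.0)
Conditions: KOH (excess), DMSO/H2O, 80 °C, argon; then 1 M HCl, 0 °C
Reagents that add atoms: potassium hydroxide, [K+].[OH-]; water, O
Why: Saponification of the two di-ortho-substituted methyl benzoates should need poorly solvated hydroxide in a dipolar solvent, the carboxylates are safe from decarboxylation while basic, and cold acidification should release the diacid without heating it.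

**Compound list**
1 | octanal | CCCCCCCC=O | starting material
2 | methyl 2-(dimethoxyphosphoryl)-2-methoxyacetate | COC(C(=O)OC)P(=O)(OC)OC | starting material
3 | methyl (Z)-2-methoxydec-2-enoate | CCCCCCC/C=C(\OC)C(=O)OC | intermediate
4 | methyl acetoacetate | CC(=O)CC(=O)OC | starting material
5 | dimethyl 2-acetyl-3-heptyl-4-methoxypentanedioate (mixture of diastereomers) | CCCCCCCC(C(OC)C(=O)OC)C(C(C)=O)C(=O)OC | intermediate (not isolated)
6 | methyl 6-heptyl-5-methoxy-2,4-dioxocyclohexane-1-carboxylate (mixture of diastereomers and enol forms) | COC(=O)C1C(=O)CC(=O)C(OC)C1CCCCCCC | intermediate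
7 | methyl (E)-dec-2-enoate | CCCCCCC/C=C/C(=O)OC | starting material
8 | dimethyl 2-acetyl-3-heptylpentanedioate (mixture of diastereomers) | CCCCCCCC(CC(=O)OC)C(C(C)=O)C(=O)OC | intermediate (not isolated)
9 | methyl 6-heptyl-2,4-dioxocyclohexane-1-carboxylate (mixture of diastereomers and enol forms) | CCCCCCCC1CC(=O)CC(=O)C1C(=O)OC | intermediate
10 | methyl 3-bromo-6-heptyl-2,4-dioxocyclohexane-1-carboxylate | CCCCCCCC1CC(=O)C(Br)C(=O)C1C(=O)OC | intermediate (not isolated)
11 | methyl 2-heptyl-4,6-dihydroxybenzoate | CCCCCCCc1cc(O)cc(O)c1C(=O)OC | intermediate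
12 | methyl 2-heptyl-6-hydroxy-4-methoxybenzoate | CCCCCCCc1cc(OC)cc(O)c1C(=O)OC | intermediate
13 | methyl 4-[(2-chloro-2-oxoacetyl)oxy]-6-heptyl-5-methoxy-2-oxocyclohex-3-ene-1-carboxylate | COC(=O)C1C(=O)C=C(OC(=O)C(Cl)=O)C(OC)C1CCCCCCC | intermediate (not isolated)
14 | methyl 4-chloro-6-heptyl-5-methoxy-2-oxocyclohex-3-ene-1-carboxylate (mixture of diastereomers) | COC(=O)C1C(=O)C=C(Cl)C(OC)C1CCCCCCC | intermediate
15 | methyl 6-heptyl-4-[3-heptyl-5-methoxy-2-(methoxycarbonyl)phenoxy]-5-methoxy-2-oxocyclohex-3-ene-1-carboxylate (mixture of diastereomers) | COC(=O)C1C(=O)C=C(Oc2cc(OC)cc(CCCCCCC)c2C(=O)OC)C(OC)C1CCCCCCC | intermediate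
16 | methyl 2-heptyl-4-[3-heptyl-5-methoxy-2-(methoxycarbonyl)phenoxy]-6-hydroxy-3-methoxybenzoate | CCCCCCCc1cc(OC)cc(Oc2cc(O)c(C(=O)OC)c(CCCCCCC)c2OC)c1C(=O)OC | intermediate
17 | 4-(2-carboxy-3-heptyl-5-methoxyphenoxy)-2-heptyl-6-hydroxy-3-methoxybenzoic acid | CCCCCCCc1cc(OC)cc(Oc2cc(O)c(C(=O)O)c(CCCCCCC)c2OC)c1C(=O)O | target

**Step count**
Total: 9 steps. Longest linear sequence: 6 steps (steps 1, 2, 6, 7, 8, 9 from octanal; the ring A branch, steps 3, 4, 5, 7, 8, 9, is equally long).

**Steps most likely to fail**

Step 2 (bears the label). The conjugate addition may be too slow, because the methoxy oxygen feeds electron density into the β-carbon of 3; self-condensation of 4 and deconjugation of 3 would then win. The fallback builds the same open-chain triester with reversed polarity by known reactions. It sets out from octanal 1 and methyl acetoacetate 4. Knoevenagel condensation (TiCl4, pyridine, THF, 0 °C) should give the doubly activated acceptor methyl 2-acetyldec-2-enoate F1. A TiCl4-promoted Mukaiyama–Michael addition (CH2Cl2, −78 °C) of the ketene silyl acetal 1,2-dimethoxy-1-(trimethylsilyloxy)ethene F2 then follows; F2 is made from methyl methoxyacetate (COCC(=O)OC) with LiN(iPr)2 and Me3SiCl in THF at −78 °C. After aqueous work-up this should give triester 5, where the fallback comes back to the route. NaOMe in MeOH then closes 5 to 6 by the same Dieckmann-type step.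

Step 6. Activation may occur at the oxygen on C3' instead of C1', which after steps 7 and 8 would carry through to the regioisomeric diaryl ether. The fallback aromatizes first and makes the ether by cross-coupling, so no enol regiochemistry is involved. It sets out from 6 and 12. Dione 6 is aromatized with Br2 in DMF (0 °C → 80 °C, as in step 4) to methyl 2-heptyl-4,6-dihydroxy-3-methoxybenzoate F3. Phenol 12 is converted with Tf2O and pyridine (CH2Cl2, 0 °C) into methyl 2-heptyl-4-methoxy-6-[(trifluoromethanesulfonyl)oxy]benzoate F4. Palladium-catalysed C–O coupling of F3 with F4 (Pd(OAc)2, tBuXPhos, K3PO4, toluene, 100 °C) should arylate the non-chelated hydroxyl para to the ester of F3. The fallback comes back to the route at 16, bypassing 14 and 15.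

Step 8. Redox-neutral loss of methanol across C5'–C6' may compete with dehydrogenation and give the arene without the C6' methoxy, or the quinone may over-oxidize a benzylic position. The fallback replaces hydride abstraction by a two-stage selenium oxidation at the β-keto ester carbon. It sets out from 15. Selenenylation (NaH, PhSeCl, THF, 0 °C) should give methyl 6-heptyl-4-[3-heptyl-5-methoxy-2-(methoxycarbonyl)phenoxy]-5-methoxy-2-oxo-1-(phenylselanyl)cyclohex-3-ene-1-carboxylate F5, with selenium entering trans to the heptyl group and hence syn to the C5' hydrogen. Oxidation with H2O2 (CH2Cl2, 0 °C → rt) gives the selenoxide of F5, F6, whose syn-elimination and tautomerization of the resulting dienone should deliver 16, where the fallback comes back to the route.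

**Further compounds**
F1 | step 2 | methyl 2-acetyldec-2-enoate (E/Z mixture) | CCCCCCCC=C(C(C)=O)C(=O)OC
F2 | step 2 | 1,2-dimethoxy-1-(trimethylsilyloxy)ethene (E/Z mixture) | COC=C(OC)O[Si](C)(C)C
F3 | step 6 | methyl 2-heptyl-4,6-dihydroxy-3-methoxybenzoate | CCCCCCCc1c(OC)c(O)cc(O)c1C(=O)OC
F4 | step 6 | methyl 2-heptyl-4-methoxy-6-[(trifluoromethanesulfonyl)oxy]benzoate | CCCCCCCc1cc(OC)cc(OS(=O)(=O)C(F)(F)F)c1C(=O)OC
F5 | step 8 | methyl 6-heptyl-4-[3-heptyl-5-methoxy-2-(methoxycarbonyl)phenoxy]-5-methoxy-2-oxo-1-(phenylselanyl)cyclohex-3-ene-1-carboxylate | COC(=O)C1([Se]c2ccccc2)C(=O)C=C(Oc2cc(OC)cc(CCCCCCC)c2C(=O)OC)C(OC)C1CCCCCCC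
F6 | step 8 | methyl 6-heptyl-4-[3-heptyl-5-methoxy-2-(methoxycarbonyl)phenoxy]-5-methoxy-2-oxo-1-(phenylseleninyl)cyclohex-3-ene-1-carboxylate | COC(=O)C1([Se](=O)c2ccccc2)C(=O)C=C(Oc2cc(OC)cc(CCCCCCC)c2C(=O)OC)C(OC)C1CCCCCCC
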